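**Plan**
- Retrosynthesis: the pyranone is cut off at C11–C3′ (Negishi coupling) and the 3‑OH is traced back to a C3 ketone. Ring B is then opened at C9–C10 after re‑forming a temporary C3–C8 bond (retro‑Grob, then retro‑[4+2]). Earlier cuts are C7–C8 (B‑alkyl Suzuki), C5–C6 with C4–CH3 (conjugate addition/methylation) and C4–side chain (B‑alkyl Suzuki).
- Forward: ring A is made first as (S)‑4‑methylcyclohexenone and is loaded with the side chain, the C5 tether and the quaternary C4. Ring B is closed onto it by an intramolecular Diels–Alder reaction, and the pyranone is attached late.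
- Enabling feature: the C3 carbonyl is flanked by the quaternary C4, so its only dienol ether is C3(OSi)=C2–C1=C10, a ring‑A 1,3‑diene whose termini are C3 and C10. A C8=C9 dienophile held by the C6–C7 tether from C5 spans exactly these termini. The pair C3=O / C8=CH2 of the target is what a Grob fragmentation of the temporary C3–C8 bond leaves behind.
- Stereochemistry: the C10 methyl centre comes from an organocatalytic Michael addition and directs C5 (anti conjugate addition), which directs C4 (anti methylation). The tethered [4+2] with a ring‑locked cis dienophile sets C10 (cis fusion) and C9. Hydride from the α‑face sets C3.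

Key step: step 10

Assumption: the (R)‑configured diphenylprolinol methyl ether is taken to give the (S)‑aldehyde 3, by analogy with the known facial sense of enamine Michael additions of propanal; if the sense is opposite, the (S)‑catalyst is used.

Locants used in names: C1–C10 as in a drimane decalin (ring A = C1–C5, C10; ring B = C5–C10), C11 = CH2 on C9, C12 = the carbon on C8 that ends as the exocyclic methylene; α = the face carrying the C10 methyl and H5 in the target, β = the other face.

**Step 1**
Reactants: 1 propanal; 2 but-3-en-2-one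
Product: 3 (S)-2-methyl-5-oxohexanal
Conditions: (R)-α,α-diphenylprolinol methyl ether (5 mol%), ethyl 3,4-dihydroxybenzoate (20 mol%), neat, 4 °C
Reagents that add atoms: none
Why: Enamine-catalysed asymmetric Michael addition of the aldehyde to the enone; the catalyst shields one face of the (E)-enamine and so sets the stereocentre that becomes C10.

**Step 2**
Reactants: 3 (S)-2-methyl-5-oxohexanal
Product: 4 (S)-4-methylcyclohex-2-en-1-one
Conditions: LiOH, i-PrOH, rt
Reagents that add atoms: none
Why: Intramolecular aldol condensation of the 1,5-keto aldehyde closes ring A, and the stereocentre ends γ to the carbonyl where it should no longer epimerise.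

**Step 3**
Reactants: 4 (S)-4-methylcyclohex-2-en-1-one
Product: 5 (S)-2-iodo-4-methylcyclohex-2-en-1-one
Conditions: I2, pyridine, CH2Cl2, 0 °C → rt
Reagents that add atoms: iodine, II
Why: α-Iodination of the enone (Johnson procedure: conjugate addition of pyridine, iodination, elimination) provides the coupling handle on the future C4.

**Step 4**
Reactants: 6 2-methylbut-3-en-2-ol
Product: 7 triethyl[(2-methylbut-3-en-2-yl)oxy]silane
Conditions: Et3SiOTf, 2,6-lutidine, CH2Cl2, 0 °C
Reagents that add atoms: triethylsilyl trifluoromethanesulfonate, CC[Si](CC)(CC)OS(=O)(=O)C(F)(F)F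
Why: Silylation of the tertiary alcohol with the silyl triflate masks the future formate oxygen through the organometallic steps.

**Step 5**
Reactants: 7 triethyl[(2-methylbut-3-en-2-yl)oxy]silane; 5 (S)-2-iodo-4-methylcyclohex-2-en-1-one
Product: 9 (S)-4-methyl-2-[3-methyl-3-(triethylsilyloxy)butyl]cyclohex-2-en-1-one, via alkylborane 8 (not isolated)
Conditions: 9-BBN, THF, rt; then 5, PdCl2(dppf) (5 mol%), AsPh3, Cs2CO3, DMF/H2O, rt
Reagents that add atoms: none
Why: Anti-Markovnikov hydroboration followed by B-alkyl Suzuki–Miyaura coupling with the α-iodoenone places the side chain on the enone α-carbon (future C4).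

**Step 6**
Reactants: 9 (S)-4-methyl-2-[3-methyl-3-(triethylsilyloxy)butyl]cyclohex-2-en-1-one
Product: 11 (2R,3R,4S)-3-ethenyl-2,4-dimethyl-2-[3-methyl-3-(triethylsilyloxy)butyl]cyclohexan-1-one, via silyl enol ether 10 (not isolated)
Conditions: CH2=CHMgBr, CuI (10 mol%), Me3SiCl, HMPA, THF, −78 °C; then MeLi, THF, 0 °C; then MeI, −78 °C → rt
Reagents that add atoms: vinylmagnesium bromide, C=C[Mg]Br; iodomethane, CI
Why: Tandem conjugate addition–enolate alkylation: the vinyl group should add anti to the C10 methyl (sets C5), and the regiodefined enolate regenerated from the silyl enol ether should be methylated anti to the new vinyl group (sets quaternary C4).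

**Step 7**
Reactants: 11 (2R,3R,4S)-3-ethenyl-2,4-dimethyl-2-[3-methyl-3-(triethylsilyloxy)butyl]cyclohexan-1-one
Product: 12 (4S,5R,6R)-5-ethenyl-4,6-dimethyl-6-[3-methyl-3-(triethylsilyloxy)butyl]cyclohex-2-en-1-one
Conditions: LiN(i-Pr)2, THF, −78 °C; then PhS(Cl)=N-t-Bu, −78 °C
Reagents that add atoms: none
Why: Mukaiyama dehydrogenation: the enolate can form only toward C2 because C4 is quaternary, and its sulfenylated derivative eliminates in situ to the C1=C2 enone.

**Step 8**
Reactants: 12 (4S,5R,6R)-5-ethenyl-4,6-dimethyl-6-[3-methyl-3-(triethylsilyloxy)butyl]cyclohex-2-en-1-one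
Product: 13 tert-butyl{[(5R,6R)-5-ethenyl-4,6-dimethyl-6-[3-methyl-3-(triethylsilyloxy)butyl]cyclohexa-1,3-dien-1-yl]oxy}dimethylsilane
Conditions: t-BuMe2SiOTf, Et3N, CH2Cl2, 0 °C → rt
Reagents that add atoms: tert-butyldimethylsilyl trifluoromethanesulfonate, CC(C)(C)[Si](C)(C)OS(=O)(=O)C(F)(F)F
Why: Soft enolisation: O-silylation and γ-deprotonation at C10 (no α′-hydrogen exists) should give the extended silyl dienol ether, a 1-silyloxycyclohexa-1,3-diene with termini C3 and C10.

**Step 9**
Reactants: 13 silyl dienol ether; 14 3-bromofuran-2(5H)-one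
Product: 16 butenolide-tethered silyl dienol ether (13 with the C5 vinyl group replaced by 2-(2-oxo-2,5-dihydrofuran-3-yl)ethyl), via alkylborane 15 (not isolated)
Conditions: 9-BBN, THF, rt; then 14, PdCl2(dppf) (5 mol%), AsPh3, K3PO4 (aq), DMF, rt
Reagents that add atoms: none
Why: 9-BBN hydroborates only the monosubstituted vinyl group, and B-alkyl Suzuki–Miyaura coupling with the α-bromobutenolide attaches the dienophile through C6–C7; the butenolide ring locks C11 and C12 cis on C8=C9.

**Step 10**
Reactants: 16 butenolide-tethered silyl dienol ether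
Product: 17 cage adduct (bicyclo[2.2.2]oct-2-ene with bridgeheads C3–OTBS and C10–CH3; new bonds C9–C10 and C3–C8; γ-lactone C12(=O)–O–C11 cis-fused on C8–C9 on the side of C1=C2)
Conditions: toluene (0.01 M), BHT (cat.), 110 °C
Reagents that add atoms: none
Why: Thermal intramolecular Diels–Alder reaction of normal electron demand, concerted but asynchronous: the ring-A diene C3(OSi)=C2–C1=C10 adds across the butenolide C8=C9, with its most nucleophilic terminus C10 bonding to the electrophilic β-carbon C9 and C3 bonding to the α-carbon C8. The closest known reaction type is the intramolecular Diels–Alder (double Michael) reaction of silyloxycyclohexadienes with tethered enoates, which gives bicyclo[2.2.2]octenes. Ring B (C5–C6–C7–C8–C9–C10) closes as a six-membered ring through the new C9–C10 bond, and the C3–C8 bond closes a temporary bridged six-membered ring (C3–C4–C5–C6–C7–C8) that is opened again in step 13. C10 is set cis to H5 because the two-carbon tether from C5 can deliver the dienophile only to the diene face on which it stands; C9 is set by suprafacial addition to the ring-locked cis alkene, because with C7 held on the C4–C5 side the lactone carbons C12 and C11 lie over C1=C2, which puts C11 trans and H9 cis to the C10 methyl; C8 and C3 are temporary stereocentres. The step needs regioselectivity (C10 to C9, not to C8), which is secured by the matching polarisation of the 1-silyloxydiene and the butenolide and by the fact that the alternative would join the two fully substituted carbons C8 and C10; facial and endo/exo selectivity are fixed by the tether.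

**Step 11**
Reactants: 17 cage adduct
Product: 18 cage diol (C11–OH and C12–OH)
Conditions: LiAlH4, THF, 0 °C
Reagents that add atoms: none
Why: Hydride reduction of the lactone to the 1,4-diol; the C3 carbonyl is masked as the bridgehead silyl ether, so nothing else should be reduced.

**Step 12**
Reactants: 18 cage diol
Product: 19 cage bis(methanesulfonate)
Conditions: MsCl (3 equiv), Et3N, CH2Cl2, −20 °C
Reagents that add atoms: methanesulfonyl chloride, CS(=O)(=O)Cl
Why: Sulfonylation of both primary hydroxyls via the sulfene, run cold with excess reagent so that bis-mesylation outruns cyclic ether formation.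

**Step 13**
Reactants: 19 cage bis(methanesulfonate)
Product: 20 cis-fused enone mesylate ([4β-(3-hydroxy-3-methylbutyl)-4α,10α-dimethyl-8(12)-methylene-3-oxo-5α-H-decal-1-en-9β-yl]methyl methanesulfonate)
Conditions: n-Bu4NF, THF, 0 °C → rt
Reagents that add atoms: none
Why: Fluoride removes the bridgehead silyl group and the C3 alkoxide triggers a Grob fragmentation (C3–C8 cleavage with loss of the C12 mesylate), which should return the C3 carbonyl as the C1=C2 enone and create the C8=C12 exocyclic methylene, while the C11 mesylate, not aligned for fragmentation, survives and the tertiary silyl ether is cleaved as well.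

**Step 14**
Reactants: 20 cis-fused enone mesylate
Product: 21 saturated C3 ketone mesylate
Conditions: [(Ph3P)CuH]6 (3 mol%), PhMe2SiH, t-BuOH, toluene, rt
Reagents that add atoms: none
Why: Copper hydride conjugate reduction (Stryker type) saturates only the enone C1=C2 bond and leaves the 1,1-disubstituted alkene and the mesylate.

**Step 15**
Reactants: 21 saturated C3 ketone mesylate
Product: 22 C11 iodide (tertiary alcohol free)
Conditions: NaI, DMF, 70 °C
Reagents that add atoms: sodium iodide, [Na+].[I-]
Why: Finkelstein displacement (SN2) of the primary mesylate by iodide.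

**Step 16**
Reactants: 22 C11 iodide
Product: 23 C11 iodide with tertiary formate
Conditions: AcOCHO, pyridine, DMAP (cat.), CH2Cl2, 0 °C → rt
Reagents that add atoms: acetic formic anhydride, CC(=O)OC=O
Why: Formylation of the only hydroxyl group by the mixed anhydride, which reacts at its more electrophilic formyl carbonyl.

**Step 17**
Reactants: 24 methyl acetoacetate; 25 malonyl dichloride
Product: 26 methyl 4-hydroxy-2-methyl-6-oxo-6H-pyran-3-carboxylate
Conditions: CH2Cl2, 0 °C → reflux
Reagents that add atoms: none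
Why: C,O-Diacylation of the β-keto ester by malonyl dichloride is a known direct route to 5-alkoxycarbonyl-4-hydroxy-6-methyl-2-pyranones.

**Step 18**
Reactants: 26 methyl 4-hydroxy-2-methyl-6-oxo-6H-pyran-3-carboxylate
Product: 27 methyl 4-hydroxy-5-iodo-2-methyl-6-oxo-6H-pyran-3-carboxylate
Conditions: N-iodosuccinimide, MeCN, rt
Reagents that add atoms: N-iodosuccinimide, O=C1CCC(=O)N1I
Why: Electrophilic iodination at the nucleophilic enol carbon between the two oxygenated carbons of the 4-hydroxy-2-pyranone.

**Step 19**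
Reactants: 27 methyl 4-hydroxy-5-iodo-2-methyl-6-oxo-6H-pyran-3-carboxylate
Product: 28 methyl 5-iodo-6-methoxy-2-methyl-4-oxo-4H-pyran-3-carboxylate
Conditions: MeOTf, CH2Cl2, rt; aq NaHCO3 work-up
Reagents that add atoms: methyl trifluoromethanesulfonate, COS(=O)(=O)C(F)(F)F
Why: O-Methylation of the neutral, internally hydrogen-bonded hydroxypyranone with a hard alkylating agent should occur at the lactone carbonyl oxygen and, after loss of the proton, give the 2-methoxy-4-pyranone regioisomer.

**Step 20**
Reactants: 23 C11 iodide with tertiary formate; 28 methyl 5-iodo-6-methoxy-2-methyl-4-oxo-4H-pyran-3-carboxylate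
Product: 30 C3 ketone carrying the pyranone and the tertiary formate, via alkylzinc iodide 29 (not isolated)
Conditions: Zn dust, LiCl, THF, 40 °C; then 28, Pd(OAc)2 (3 mol%), SPhos (6 mol%), THF/NMP, rt
Reagents that add atoms: none
Why: LiCl-assisted zinc insertion into the primary iodide tolerates ketone and formate, and Negishi sp3–sp2 coupling forms the C11–pyranone bond without passing through an epimerisable C9 aldehyde.

**Step 21**
Reactants: 30 C3 ketone carrying the pyranone and the tertiary formate
Product: 31 target, (3S,4R,5R,9S,10S) in the locants above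
Conditions: LiBH(s-Bu)3, THF, −78 °C; pH 7 buffer
Reagents that add atoms: none
Why: Substrate-controlled ketone reduction with a bulky hydride, which should attack the hindered C3 ketone from the α-face, away from the axial C6 methylene and the β side chain, to give the 3β-alcohol, while formate, ester and pyranone react more slowly at −78 °C.

**Compound list**
1 | propanal | CCC=O | starting material
2 | but-3-en-2-one | CC(=O)C=C | starting material
3 | (S)-2-methyl-5-oxohexanal | C[C@H](C=O)CCC(C)=O | intermediate
4 | (S)-4-methylcyclohex-2-en-1-one | C[C@H]1CCC(=O)C=C1 | intermediate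
5 | (S)-2-iodo-4-methylcyclohex-2-en-1-one | C[C@H]1CCC(=O)C(I)=C1 | intermediate
6 | 2-methylbut-3-en-2-ol | CC(C)(O)C=C | starting material
7 | triethyl[(2-methylbut-3-en-2-yl)oxy]silane | CC[Si](CC)(CC)OC(C)(C)C=C | intermediate
8 | 9-[3-methyl-3-(triethylsilyloxy)butyl]-9-borabicyclo[3.3.1]nonane | CC[Si](CC)(CC)OC(C)(C)CCB1C2CCCC1CCC2 | intermediate (not isolated)
9 | (S)-4-methyl-2-[3-methyl-3-(triethylsilyloxy)butyl]cyclohex-2-en-1-one | C[C@H]1CCC(=O)C(CCC(C)(C)O[Si](CC)(CC)CC)=C1 | intermediate
10 | trimethyl{[(3R,4S)-3-ethenyl-4-methyl-2-[3-methyl-3-(triethylsilyloxy)butyl]cyclohex-1-en-1-yl]oxy}silane | C=C[C@H]1C(CCC(C)(C)O[Si](CC)(CC)CC)=C(O[Si](C)(C)C)CC[C@@H]1C | intermediate (not isolated)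
11 | (2R,3R,4S)-3-ethenyl-2,4-dimethyl-2-[3-methyl-3-(triethylsilyloxy)butyl]cyclohexan-1-one | C=C[C@H]1[C@@](C)(CCC(C)(C)O[Si](CC)(CC)CC)C(=O)CC[C@@H]1C | intermediate
12 | (4S,5R,6R)-5-ethenyl-4,6-dimethyl-6-[3-methyl-3-(triethylsilyloxy)butyl]cyclohex-2-en-1-one | C=C[C@H]1[C@@](C)(CCC(C)(C)O[Si](CC)(CC)CC)C(=O)C=C[C@@H]1C | intermediate
13 | tert-butyl{[(5R,6R)-5-ethenyl-4,6-dimethyl-6-[3-methyl-3-(triethylsilyloxy)butyl]cyclohexa-1,3-dien-1-yl]oxy}dimethylsilane | C=C[C@H]1[C@@](C)(CCC(C)(C)O[Si](CC)(CC)CC)C(O[Si](C)(C)C(C)(C)C)=CC=C1C | intermediate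
14 | 3-bromofuran-2(5H)-one | O=C1OCC=C1Br | starting material
15 | 9-BBN adduct of 13 at the vinyl group (boron on terminal carbon C7) | B1(CC[C@H]2[C@@](C)(CCC(C)(C)O[Si](CC)(CC)CC)C(O[Si](C)(C)C(C)(C)C)=CC=C2C)C2CCCC1CCC2 | intermediate (not isolated)
16 | butenolide-tethered silyl dienol ether (13 with vinyl replaced by 2-(2-oxo-2,5-dihydrofuran-3-yl)ethyl; C4 and C5 as in 13) | O=C1OCC=C1CC[C@H]2[C@@](C)(CCC(C)(C)O[Si](CC)(CC)CC)C(O[Si](C)(C)C(C)(C)C)=CC=C2C | intermediate
17 | cage adduct: bicyclo[2.2.2]oct-2-ene (bridgeheads C3–OTBS, C10–CH3), bonds C9–C10 and C3–C8, γ-lactone C12(=O)–O–C11 cis-fused on C8–C9 over C1=C2, C6–C7 bridge from C5 to C8 | O=C3[C@]15CC[C@H]2[C@@](C)(CCC(C)(C)O[Si](CC)(CC)CC)[C@]5(O[Si](C)(C)C(C)(C)C)C=C[C@@]2(C)[C@H]1CO3 | intermediate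
18 | cage diol (17 with the lactone reduced to C11–OH and C12–OH) | OC[C@]15CC[C@H]2[C@@](C)(CCC(C)(C)O[Si](CC)(CC)CC)[C@]5(O[Si](C)(C)C(C)(C)C)C=C[C@@]2(C)[C@H]1CO | intermediate
19 | cage bis(methanesulfonate) of 18 | CS(=O)(=O)OC[C@]15CC[C@H]2[C@@](C)(CCC(C)(C)O[Si](CC)(CC)CC)[C@]5(O[Si](C)(C)C(C)(C)C)C=C[C@@]2(C)[C@H]1COS(C)(=O)=O | intermediate
20 | [4β-(3-hydroxy-3-methylbutyl)-4α,10α-dimethyl-8(12)-methylene-3-oxo-5α-H-decal-1-en-9β-yl]methyl methanesulfonate (cis-fused) | C=C1CC[C@H]2[C@@](C)(CCC(C)(C)O)C(=O)C=C[C@@]2(C)[C@H]1COS(C)(=O)=O | intermediate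
21 | 1,2-dihydro derivative of 20 (saturated C3 ketone, C11 mesylate) | C=C1CC[C@H]2[C@@](C)(CCC(C)(C)O)C(=O)CC[C@@]2(C)[C@H]1COS(C)(=O)=O | intermediate
22 | 9β-(iodomethyl)-4β-(3-hydroxy-3-methylbutyl)-4α,10α-dimethyl-8(12)-methylene-5α-H-decalin-3-one | C=C1CC[C@H]2[C@@](C)(CCC(C)(C)O)C(=O)CC[C@@]2(C)[C@H]1CI | intermediate
23 | formate ester of 22 at the tertiary hydroxyl | C=C1CC[C@H]2[C@@](C)(CCC(C)(C)OC=O)C(=O)CC[C@@]2(C)[C@H]1CI | intermediate
24 | methyl acetoacetate | COC(=O)CC(C)=O | starting material
25 | malonyl dichloride | O=C(Cl)CC(=O)Cl | starting material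
26 | methyl 4-hydroxy-2-methyl-6-oxo-6H-pyran-3-carboxylate | COC(=O)C1=C(C)OC(=O)C=C1O | intermediate
27 | methyl 4-hydroxy-5-iodo-2-methyl-6-oxo-6H-pyran-3-carboxylate | COC(=O)C1=C(C)OC(=O)C(I)=C1O | intermediate
28 | methyl 5-iodo-6-methoxy-2-methyl-4-oxo-4H-pyran-3-carboxylate | COC(=O)c1c(C)oc(OC)c(I)c1=O | intermediate
29 | alkylzinc iodide from 23 (C11–ZnI) | C=C1CC[C@H]2[C@@](C)(CCC(C)(C)OC=O)C(=O)CC[C@@]2(C)[C@H]1C[Zn]I | intermediate (not isolated)
30 | 3-oxo precursor of the target (C3 ketone, tertiary formate, pyranone on C11) | C=C1CC[C@H]2[C@@](C)(CCC(C)(C)OC=O)C(=O)CC[C@@]2(C)[C@H]1Cc1c(OC)oc(C)c(C(=O)OC)c1=O | intermediate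
31 | target: methyl 5-{[(3S,4R,5R,9S,10S)-4-(3-formyloxy-3-methylbutyl)-3-hydroxy-4,10-dimethyl-8(12)-methylenedecalin-9-yl]methyl}-6-methoxy-2-methyl-4-oxo-4H-pyran-3-carboxylate (3β-OH, 4α-CH3, 5α-H, 9β-CH2, 10α-CH3) | C=C1CC[C@H]2[C@@](C)(CCC(C)(C)OC=O)[C@@H](O)CC[C@@]2(C)[C@H]1Cc1c(OC)oc(C)c(C(=O)OC)c1=O | target

**Step count and risks**
Total: 21 steps. Longest linear sequence: 17 steps (1, 2, 3, 5–16, 20, 21).

Steps most likely to fail:

1. Step 9. The silyl dienol ether may hydrolyse, and the bromobutenolide may decompose, under the aqueous basic coupling conditions; cycloaddition may also start before the product is isolated. Fallback: set out from ketone 11 and couple at the ketone stage with a dienophile that is inert to soft enolisation. Hydroboration of 11 with 9-BBN gives the alkylborane F1, which is coupled (PdCl2(dppf), Cs2CO3) with dimethyl bromomaleate to the keto maleate F2. Dehydrogenation with IBX, which needs no strong base, gives the enone maleate F3, and t-BuMe2SiOTf/Et3N gives the silyl dienol ether maleate F4. Heating effects the same intramolecular Diels–Alder reaction, now with a doubly activated dienophile, to the cage diester F5, and LiAlH4 reduces both esters to diol 18, where the route is rejoined.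

2. Step 13 (with its preparation in step 12). The cis-1,4-diol may close to a cyclic ether during sulfonylation, fluoride may displace or eliminate the C11 mesylate, or fragmentation may be incomplete. Fallback: set out from diol 18 and differentiate the two arms before fragmentation. Selective silylation of the less hindered C11 hydroxyl (t-BuMe2SiCl, imidazole) gives the mono-silyl ether F6, and mesylation of the neopentyl C12 hydroxyl gives F7. n-Bu4NF then removes all silyl groups and triggers the Grob fragmentation to the enone diol F8, and selective mesylation of its primary hydroxyl (MsCl, Et3N, −20 °C) returns enone mesylate 20.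

3. Step 21. Hydride attack on the tertiary formate, or its loss on work-up, may compete with reduction of the hindered ketone. Fallback: set out from 30 and install the formate after the alcohol is set. Reduction with excess LiBH(s-Bu)3 at 0 °C, accepting cleavage of the formate, gives the 3β,tertiary diol F9. The secondary hydroxyl is silylated selectively (Et3SiCl, imidazole) to give F10, the tertiary hydroxyl is formylated with acetic formic anhydride to give F11, and HF·pyridine removes the silyl group to give target 31.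

**Further compounds**
F1 | step 9 | 9-BBN adduct of 11 at the vinyl group | B1(CC[C@H]2[C@@](C)(CCC(C)(C)O[Si](CC)(CC)CC)C(=O)CC[C@@H]2C)C2CCCC1CCC2
F2 | step 9 | keto maleate (11 with vinyl replaced by 2-[cis-1,2-bis(methoxycarbonyl)ethenyl]ethyl) | COC(=O)/C=C(\C(=O)OC)CC[C@H]1[C@@](C)(CCC(C)(C)O[Si](CC)(CC)CC)C(=O)CC[C@@H]1C
F3 | step 9 | enone maleate (C1=C2 enone of F2) | COC(=O)/C=C(\C(=O)OC)CC[C@H]1[C@@](C)(CCC(C)(C)O[Si](CC)(CC)CC)C(=O)C=C[C@@H]1C
F4 | step 9 | silyl dienol ether maleate | COC(=O)/C=C(\C(=O)OC)CC[C@H]1[C@@](C)(CCC(C)(C)O[Si](CC)(CC)CC)C(O[Si](C)(C)C(C)(C)C)=CC=C1C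
F5 | step 9 | cage diester (as 17, with methyl esters at C12 and C11 in place of the lactone) | COC(=O)[C@]15CC[C@H]2[C@@](C)(CCC(C)(C)O[Si](CC)(CC)CC)[C@]5(O[Si](C)(C)C(C)(C)C)C=C[C@@]2(C)[C@H]1C(=O)OC
F6 | step 13 | cage diol mono(tert-butyldimethylsilyl) ether at C11–O | OC[C@]15CC[C@H]2[C@@](C)(CCC(C)(C)O[Si](CC)(CC)CC)[C@]5(O[Si](C)(C)C(C)(C)C)C=C[C@@]2(C)[C@H]1CO[Si](C)(C)C(C)(C)C
F7 | step 13 | C12 methanesulfonate of F6 | CS(=O)(=O)OC[C@]15CC[C@H]2[C@@](C)(CCC(C)(C)O[Si](CC)(CC)CC)[C@]5(O[Si](C)(C)C(C)(C)C)C=C[C@@]2(C)[C@H]1CO[Si](C)(C)C(C)(C)C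
F8 | step 13 | enone diol (20 with C11–OH in place of the mesylate) | C=C1CC[C@H]2[C@@](C)(CCC(C)(C)O)C(=O)C=C[C@@]2(C)[C@H]1CO
F9 | step 21 | 3β,tertiary diol (target without the formyl group) | C=C1CC[C@H]2[C@@](C)(CCC(C)(C)O)[C@@H](O)CC[C@@]2(C)[C@H]1Cc1c(OC)oc(C)c(C(=O)OC)c1=O
F10 | step 21 | 3β-O-triethylsilyl ether of F9 | C=C1CC[C@H]2[C@@](C)(CCC(C)(C)O)[C@@H](O[Si](CC)(CC)CC)CC[C@@]2(C)[C@H]1Cc1c(OC)oc(C)c(C(=O)OC)c1=O
F11 | step 21 | 3β-O-triethylsilyl ether of the target | C=C1CC[C@H]2[C@@](C)(CCC(C)(C)OC=O)[C@@H](O[Si](CC)(CC)CC)CC[C@@]2(C)[C@H]1Cc1c(OC)oc(C)c(C(=O)OC)c1=O
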